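## Analysis of the target

Compound 22 is a linear tridepside: three benzene rings joined head to tail by two aryl ester bonds. Ring A carries the methyl ester, ring B is the central ring and ring C is the phenolic end. Each ring has the same skeleton: an acyl carbon on C1, flanked by an oxygen at C2 and a methyl group at C6, with a second oxygen at C4 para to C1. On rings A and B the C2 oxygen is a methyl ether and the C4 oxygen is acylated; on ring C both oxygens are free hydroxyls. There is no stereocentre and no ring other than the three arenes, so the problem is one of substitution pattern and of the order in which the esters are made. The sensitive groups are the two depside esters, which are esters of phenols standing para to a carbonyl group and therefore carry good leaving groups, and the two hydroxyls of ring C, which must stay masked until the end. Two things make the synthesis awkward. Every acyl carbon to be esterified sits between two ortho substituents, and on rings A and B the C2 and C4 oxygens must be told apart against the innate preference, because an orsellinate alkylates first at the free C4 hydroxyl and not at the hydrogen-bonded C2 hydroxyl. The strategy rests on the three adjacent carbons C6 (methyl), C1 (carboxyl) and C2 (methoxy) of rings A and B: this is the pattern left when an aryne with a methoxy group beside the triple bond takes a carbon nucleophile at the far carbon and an electrophile at the near one. If the C4 oxygen passes through that step as a bulky silyl ether, one intermediate, acid 9, has the two oxygens differentiated from the start and serves as ring B directly and as ring A after esterification.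

## Retrosynthetic reasoning

22 from 21. The two O–benzyl bonds on ring C are cut last. Free ring C hydroxyls would compete as nucleophiles in any acylation, so they stay as benzyl ethers until both depside bonds exist. Hydrogenolysis is neutral and leaves aryl esters, methyl ethers and the methyl ester alone.

21 from 15 and 19 (through acyl chloride 20). The ester C–O bond between the ring C acyl carbon and O4 of ring B is cut. This makes the route convergent: the two-ring phenol 15 is the nucleophile and the ring C acid 19, which is made in two steps, is the electrophile. The forward step has to acylate the single free hydroxyl of 15 at a carbonyl with two ortho substituents without disturbing the depside bond already present.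

19 from 18, and 18 from 16 and 17. The ring C acid comes from methyl orsellinate 16 by benzylation of both hydroxyls with 17 and hydrolysis of the hindered methyl ester. Ring C needs no differentiation of its oxygens, so the natural product-derived starting material is the shortest source.

15 from 14, and 14 from 12 and 9 (through acyl chloride 13). The silyl ether on O4 of ring B is removed after the ester between the ring B acyl carbon and O4 of ring A has been made. The silyl group keeps acid 9 from acylating itself, and buffered fluoride removes it under conditions that a hindered aryl ester should survive. The cut is placed at this ester because both halves then come from one compound.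

12 from 11, and 11 from 9 and 10. Ring A is the same acid 9 in a different state: O-methylation of the carboxylate with 10, then removal of the silyl group, gives the ring A phenol 12. No separate synthesis of ring A is needed.

9 from 3, 4 and 5 (through 6, 7 and 8). The C6–CH3 bond and the C1–CO2H bond are cut together. In the forward direction the aryne 7, generated from the ortho-lithiated fluoride 6, takes the methyl group of 4 at the carbon remote from methoxy, and the resulting arylmagnesium 8 takes up 5 at the carbon next to methoxy. Two carbon substituents are placed in one operation on a ring that already has both oxygens in their final, different forms.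

3 from 1 and 2. The silyl ether is made from the phenol 1 and the silyl chloride 2. The triisopropylsilyl group is chosen because it survives alkyllithium and Grignard reagents and shields the two ring hydrogens beside it from the base.

## Alternatives that were turned down

Alternative 1: Ring A would be taken apart into a four-carbon vinylketene unit and a two-carbon alkyne (Danheiser benzannulation).
- Forward key step: irradiation of the diazo keto ester A2 triggers a Wolff rearrangement in which the isopropenyl group migrates to the carbene carbon. The resulting vinylketene adds methoxyethyne A3 in a (2+2) sense; four-electron opening of the cyclobutenone and six-electron closure then give the ring A phenol A1, which has the constitution of 12.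
- For: the position of every substituent follows from the mechanism, the C4 hydroxyl arrives free and already distinct from the C2 methoxy, and no cryogenic organometallic step is needed. For ring A alone it is shorter than the chosen route, which needs four steps to reach 12.
- Against: A2 has to be made by diazo transfer onto a polymerisable unsaturated keto ester. A3 is a low-boiling, unstable alkyne. The ketene carries an ester on its substituted carbon and can react as a heterodiene with the electron-rich alkyne, which diverts material from the (2+2) path. The photochemical step limits scale.
- Comparison: ring B is needed as the acid with O4 masked, and from A1 that costs a protection and a hydrolysis of a hindered ester. The chosen key step delivers 9 in exactly that state from a stable arene and stock reagents, and one intermediate serves both rings.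

Alternative 2: The C2–O bonds of rings A and B would be cut, so that the two-ring depside A5 is assembled without its C2 oxygens.
- Forward key step: a divalent ruthenium arene catalyst with an aryl iodine bis(trifluoroacetate) oxidant in a strongly acidic fluorinated medium hydroxylates A5. Each ester carbonyl directs the metal to the only free ortho C–H of its ring, and A4 results.
- For: this is the strongest of the four on step economy in principle. The building blocks are simple, the site is defined because C6 is blocked by the methyl group, and the C2/C4 differentiation problem does not arise because the C2 oxygen enters after C4 is settled.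
- Against: both rings must react, so partly hydroxylated material is likely. The directing group on ring B is an aryl ester, a weaker donor than the alkyl ester on ring A. The medium can exchange acyl groups at the depside bond. The oxidant attacks alkoxyarenes at the positions ortho to the C4 oxygen, which are the innately nucleophilic ones, and the product A4 is more easily oxidised than A5. The benzyl ether is also exposed. Two O-methylations and a debenzylation would still be needed to reach 15.
- Comparison: the chosen route fixes every position by effects built into a simple arene before any labile ester exists, at the price of more steps.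

Alternative 3: Ring B would be cut at C1–C2 and C5–C6 into the ketene acetal diene A7 and the alkyne of the aryl but-2-ynoate A8.
- Forward key step: the nucleophilic CH2 terminus of A7 bonds to the methyl-bearing alkyne carbon and the acetal carbon to the ester-bearing carbon. Loss of one methoxy group as the alcohol and collapse of the silyl enol ether aromatise the adduct to the two-ring phenol A6, which has the constitution of 15.
- For: ring B is built already attached to ring A, so the hindered esterification is avoided. The regiochemistry is reliable, no protecting group is needed, and the same cycloaddition could supply ring A. On step count it is clearly stronger than the chosen route.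
- Against: a but-2-ynoate is a sluggish dienophile because the methyl group hinders and deactivates the alkyne, so heat is needed. A7 is a thermally and hydrolytically fragile, strongly nucleophilic diene. A8 is an ester of an acidic phenol and a Michael acceptor, so acyl transfer to the diene and conjugate addition compete with cycloaddition.
- Comparison: in the chosen route both C–C bonds are made on a robust monocyclic arene, and a failed esterification is easier to repair than a failed ring construction on an advanced ester.

Key step: step 2

Remark: 3-fluoro-5-methoxyphenol (1) is taken to be a purchasable compound. Acid 9 is prepared once and divided between steps 3 and 5.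

## Route

Step 1
Reactants: 1 3-fluoro-5-methoxyphenol; 2 chlorotriisopropylsilane
Product: 3 (3-fluoro-5-methoxyphenoxy)triisopropylsilane
Conditions: imidazole, DMF, rt
Reagents that add atoms: chlorotriisopropylsilane, CC(C)[Si](Cl)(C(C)C)C(C)C
Why: Standard silylation of a phenol with a silyl chloride and imidazole; the bulky silyl ether tolerates alkyllithium and Grignard reagents and screens the two ring hydrogens beside it.

Step 2
Reactants: 3 (3-fluoro-5-methoxyphenoxy)triisopropylsilane; 4 methylmagnesium bromide; 5 carbon dioxide
Product: 9 2-methoxy-6-methyl-4-(triisopropylsilyloxy)benzoic acid, via aryllithium 6 (not isolated), via aryne 7 (not isolated), via arylmagnesium bromide 8 (not isolated)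
Conditions: s-BuLi (1.0 equiv), THF, −78 °C; MeMgBr (3 equiv), −78 °C to rt; CO2 (gas), 0 °C; then 1 M HCl
Reagents that add atoms: methylmagnesium bromide, C[Mg]Br; carbon dioxide, O=C=O
Why: s-BuLi removes the ring hydrogen of 3 that lies between fluorine and methoxy (directed ortho-metalation) to give 6, which should be stable at −78 °C. After 4 is added and the mixture warms, metal fluoride is expelled and aryne 7 forms; the methyl group of 4 adds across the strained triple bond (carbomagnesiation) to give 8, and 5 inserts into the carbon–magnesium bond to give the carboxylate, which acid sets free as 9. The closest known reaction type is the one-flask conversion of 3-haloanisoles into 2-alkoxy-6-alkylbenzoic acids by way of 3-methoxybenzyne, addition of an organolithium or Grignard reagent and carboxylation. No ring is closed and no stereocentre is formed; two C–C bonds (C6–CH3 and C1–CO2H) are made. The first selectivity needed is the site of lithiation: the hydrogen between F and OMe is acidified by both neighbours and the methoxy oxygen can bind lithium, whereas the hydrogen between F and the silyl ether is screened by the isopropyl groups and its oxygen is a poor ligand, and the third hydrogen has no fluorine beside it. The second is the direction of addition to 7: methyl attacks the aryne carbon remote from methoxy because the negative charge then develops on the carbon next to the inductively withdrawing oxygen, which can also chelate magnesium; the silyloxy group, meta to the attacked carbon, should have little influence. An excess of 4 and transmetalation of 6 to magnesium before fluoride loss are meant to keep the aryl metal species from adding to 7 themselves.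

Step 3
Reactants: 9 2-methoxy-6-methyl-4-(triisopropylsilyloxy)benzoic acid; 10 iodomethane
Product: 11 methyl 2-methoxy-6-methyl-4-(triisopropylsilyloxy)benzoate
Conditions: MeI, KHCO3, DMF, rt
Reagents that add atoms: iodomethane, CI
Why: SN2 O-alkylation of the carboxylate; attack occurs at the methyl carbon of 10, so the two ortho substituents that would block a Fischer esterification do not interfere, and the weak base KHCO3 should leave the aryl silyl ether intact.

Step 4
Reactants: 11 methyl 2-methoxy-6-methyl-4-(triisopropylsilyloxy)benzoate
Product: 12 methyl 4-hydroxy-2-methoxy-6-methylbenzoate (ring A phenol)
Conditions: Bu4NF, AcOH, THF, 0 °C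
Reagents that add atoms: none
Why: Fluoride-mediated cleavage of the Si–O bond; acetic acid protonates the phenoxide as it forms, so the methyl ester is not exposed to a basic medium.

Step 5
Reactants: 9 2-methoxy-6-methyl-4-(triisopropylsilyloxy)benzoic acid; 12 methyl 4-hydroxy-2-methoxy-6-methylbenzoate
Product: 14 methyl 2-methoxy-4-{[2-methoxy-6-methyl-4-(triisopropylsilyloxy)benzoyl]oxy}-6-methylbenzoate (silyl-protected two-ring depside), via acyl chloride 13 (not isolated)
Conditions: 1-chloro-N,N,2-trimethylprop-1-en-1-amine (Ghosez reagent), CH2Cl2, 0 °C to rt; then 12, Et3N, DMAP (cat.), CH2Cl2, rt
Reagents that add atoms: none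
Why: The acid is converted into acyl chloride 13 under neutral conditions that spare the silyl ether, and 13 acylates the only hydroxyl of 12 under nucleophilic catalysis by DMAP; the ortho and para oxygen donors help 13 ionise toward an acylpyridinium or acylium species, which offsets the steric shielding of the carbonyl.

Step 6
Reactants: 14 silyl-protected two-ring depside
Product: 15 methyl 4-[(4-hydroxy-2-methoxy-6-methylbenzoyl)oxy]-2-methoxy-6-methylbenzoate (two-ring phenol)
Conditions: Bu4NF, AcOH, THF, 0 °C
Reagents that add atoms: none
Why: Buffered fluoride desilylation; the depside carbonyl is shielded by its ortho methoxy and ortho methyl groups, and acetic acid keeps the phenoxide concentration low, so acyl exchange at the aryl ester should not compete.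

Step 7
Reactants: 16 methyl orsellinate (methyl 2,4-dihydroxy-6-methylbenzoate); 17 benzyl bromide
Product: 18 methyl 2,4-bis(benzyloxy)-6-methylbenzoate
Conditions: BnBr (excess), K2CO3, DMF, 60 °C
Reagents that add atoms: benzyl bromide, BrCc1ccccc1
Why: Williamson ether synthesis on both phenols; excess halide and warming are used because the C2 hydroxyl is hydrogen-bonded to the ester and reacts after the C4 hydroxyl.

Step 8
Reactants: 18 methyl 2,4-bis(benzyloxy)-6-methylbenzoate
Product: 19 2,4-bis(benzyloxy)-6-methylbenzoic acid
Conditions: KOH, DMSO/H2O, 90 °C; then cold 1 M HCl
Reagents that add atoms: potassium hydroxide, [K+].[OH-]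
Why: Saponification of a di-ortho-substituted ester, run in aqueous DMSO where hydroxide is poorly solvated and reactive enough to reach the crowded carbonyl; benzyl ethers are inert to base, and cold acidification avoids decarboxylation of the electron-rich acid.

Step 9
Reactants: 19 2,4-bis(benzyloxy)-6-methylbenzoic acid; 15 two-ring phenol
Product: 21 methyl 4-({4-[(2,4-bis(benzyloxy)-6-methylbenzoyl)oxy]-2-methoxy-6-methylbenzoyl}oxy)-2-methoxy-6-methylbenzoate (dibenzyl tridepside), via acyl chloride 20 (not isolated)
Conditions: (COCl)2, DMF (cat.), CH2Cl2, 0 °C to rt, evaporate; then 15, Et3N, DMAP (cat.), CH2Cl2, rt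
Reagents that add atoms: none
Why: Acyl chloride formation followed by DMAP-catalysed acylation of the single free hydroxyl of 15, the same reaction type as step 5; the benzyl ethers tolerate the activation and the two alkoxy donors again assist ionisation of the hindered acyl chloride.

Step 10
Reactants: 21 dibenzyl tridepside
Product: 22 methyl 4-({4-[(2,4-dihydroxy-6-methylbenzoyl)oxy]-2-methoxy-6-methylbenzoyl}oxy)-2-methoxy-6-methylbenzoate (target, CNP0514431.0)
Conditions: H2 (1 atm), 10% Pd/C, EtOAc, rt
Reagents that add atoms: none
Why: Hydrogenolysis of the two aryl benzyl ethers; aryl esters, methyl ethers and the methyl ester are not reduced, and the neutral, non-nucleophilic solvent gives the freed phenols no opportunity for acyl exchange.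

## Compound list

1 | 3-fluoro-5-methoxyphenol | COc1cc(O)cc(F)c1 | starting material
2 | chlorotriisopropylsilane | CC(C)[Si](Cl)(C(C)C)C(C)C | starting material
3 | (3-fluoro-5-methoxyphenoxy)triisopropylsilane | COc1cc(F)cc(O[Si](C(C)C)(C(C)C)C(C)C)c1 | intermediate
4 | methylmagnesium bromide | C[Mg]Br | starting material
5 | carbon dioxide | O=C=O | starting material
6 | [2-fluoro-6-methoxy-4-(triisopropylsilyloxy)phenyl]lithium | COc1cc(O[Si](C(C)C)(C(C)C)C(C)C)cc(F)c1[Li] | intermediate
7 | 3-methoxy-5-(triisopropylsilyloxy)benzyne | COC1=CC(O[Si](C(C)C)(C(C)C)C(C)C)=CC#C1 | intermediate
8 | [2-methoxy-6-methyl-4-(triisopropylsilyloxy)phenyl]magnesium bromide | COc1cc(O[Si](C(C)C)(C(C)C)C(C)C)cc(C)c1[Mg]Br | intermediate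
9 | 2-methoxy-6-methyl-4-(triisopropylsilyloxy)benzoic acid | COc1cc(O[Si](C(C)C)(C(C)C)C(C)C)cc(C)c1C(=O)O | intermediate
10 | iodomethane | CI | starting material
11 | methyl 2-methoxy-6-methyl-4-(triisopropylsilyloxy)benzoate | COC(=O)c1c(C)cc(O[Si](C(C)C)(C(C)C)C(C)C)cc1OC | intermediate
12 | methyl 4-hydroxy-2-methoxy-6-methylbenzoate | COC(=O)c1c(C)cc(O)cc1OC | intermediate
13 | 2-methoxy-6-methyl-4-(triisopropylsilyloxy)benzoyl chloride | COc1cc(O[Si](C(C)C)(C(C)C)C(C)C)cc(C)c1C(Cl)=O | intermediate
14 | methyl 2-methoxy-4-{[2-methoxy-6-methyl-4-(triisopropylsilyloxy)benzoyl]oxy}-6-methylbenzoate | COC(=O)c1c(C)cc(OC(=O)c2c(C)cc(O[Si](C(C)C)(C(C)C)C(C)C)cc2OC)cc1OC | intermediate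
15 | methyl 4-[(4-hydroxy-2-methoxy-6-methylbenzoyl)oxy]-2-methoxy-6-methylbenzoate | COC(=O)c1c(C)cc(OC(=O)c2c(C)cc(O)cc2OC)cc1OC | intermediate
16 | methyl orsellinate (methyl 2,4-dihydroxy-6-methylbenzoate) | COC(=O)c1c(C)cc(O)cc1O | starting material
17 | benzyl bromide | BrCc1ccccc1 | starting material
18 | methyl 2,4-bis(benzyloxy)-6-methylbenzoate | COC(=O)c1c(C)cc(OCc2ccccc2)cc1OCc1ccccc1 | intermediate
19 | 2,4-bis(benzyloxy)-6-methylbenzoic acid | OC(=O)c1c(C)cc(OCc2ccccc2)cc1OCc1ccccc1 | intermediate
20 | 2,4-bis(benzyloxy)-6-methylbenzoyl chloride | ClC(=O)c1c(C)cc(OCc2ccccc2)cc1OCc1ccccc1 | intermediate
21 | methyl 4-({4-[(2,4-bis(benzyloxy)-6-methylbenzoyl)oxy]-2-methoxy-6-methylbenzoyl}oxy)-2-methoxy-6-methylbenzoate | COC(=O)c1c(C)cc(OC(=O)c2c(C)cc(OC(=O)c3c(C)cc(OCc4ccccc4)cc3OCc3ccccc3)cc2OC)cc1OC | intermediate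
22 | methyl 4-({4-[(2,4-dihydroxy-6-methylbenzoyl)oxy]-2-methoxy-6-methylbenzoyl}oxy)-2-methoxy-6-methylbenzoate | COC(=O)c1c(C)cc(OC(=O)c2c(C)cc(OC(=O)c3c(C)cc(O)cc3O)cc2OC)cc1OC | target

## Step count and risk

Total step count: 10. Longest linear sequence: 8 steps (steps 1, 2, 3, 4, 5, 6, 9 and 10); steps 7 and 8 form the side branch to the ring C acid.

Step 2 (key step).
- What may go wrong: the aryl metal species 6 or 8 may add to aryne 7 in competition with the methyl reagent and build biaryls. Fluoride expulsion may be slow once the aryl metal has been transferred to magnesium. Part of 8 may be protonated before carboxylation. Each process lowers the amount of 9 without changing its structure.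
- Fallback, known chemistry without an aryne: from 3, the same directed lithiation is followed at −78 °C directly by CO2 to give 2-fluoro-6-methoxy-4-(triisopropylsilyloxy)benzoic acid F1. Treating F1 with excess MeMgBr in THF should replace the fluoride ortho to the magnesium carboxylate by methyl, a carboxylate-assisted nucleophilic aromatic substitution known for unprotected 2-fluorobenzoic acids with Grignard and organolithium reagents. Fluoride is expected to leave in preference to methoxide because its carbon is the more electrophilic site for the addition step. The path returns to the route at 9. The carboxyl is in place before the methyl, so the outcome no longer depends on the direction of addition to an aryne.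

Step 5.
- What may go wrong: the silyl ether may erode during activation, after which the freed phenol of one molecule is acylated by another. Acyl transfer to the weakly nucleophilic phenol 12 may also be slow because of the two ortho substituents.
- Fallback, change of protecting group: a benzyl ether allows more forcing activation and needs no fluoride step. From 12, benzylation with 17 (K2CO3, DMF) gives methyl 4-(benzyloxy)-2-methoxy-6-methylbenzoate F2. KOH in DMSO/H2O gives 4-(benzyloxy)-2-methoxy-6-methylbenzoic acid F3. (COCl)2 with catalytic DMF gives 4-(benzyloxy)-2-methoxy-6-methylbenzoyl chloride F4, which acylates a second portion of 12 (Et3N, DMAP) to methyl 4-{[4-(benzyloxy)-2-methoxy-6-methylbenzoyl]oxy}-2-methoxy-6-methylbenzoate F5. Hydrogenolysis (H2, Pd/C, EtOAc) returns to the route at 15. This branch replaces steps 5 and 6, so it also removes the exposure of the depside ester to fluoride in step 6.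

Step 9.
- What may go wrong: acylation of the electron-poor phenol 15 at the di-ortho-substituted carbonyl may be slow. If the reaction has to be forced, DMAP may exchange acyl groups at the depside ester already present in 15.
- Fallback, acid-mediated acylium pathway in place of base-mediated addition–elimination: from 19, (CF3CO)2O in toluene at rt gives 2,4-bis(benzyloxy)-6-methylbenzoic trifluoroacetic anhydride F6. F6 ionises to an acylium ion stabilised by the ortho and para benzyloxy groups and is trapped by 15, returning to the route at 21. No nucleophilic catalyst is present, so the existing depside ester is not opened to exchange, and ortho substitution favours ionisation.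

Step 8.
- What may go wrong: hydrolysis may stay incomplete because the tetrahedral intermediate is crowded between benzyloxy and methyl. The electron-rich acid may decarboxylate if heating or acidification is pushed.
- Fallback, cleavage at the methyl carbon instead of the carbonyl: from 18, LiSPr in HMPA or DMPU at rt removes the ester methyl by SN2 attack (alkyl–oxygen cleavage), which is indifferent to the ortho substituents. Acidification gives 19. No new compound arises on this path (F0).

## Further compounds

F1 | step 2 | 2-fluoro-6-methoxy-4-(triisopropylsilyloxy)benzoic acid | COc1cc(O[Si](C(C)C)(C(C)C)C(C)C)cc(F)c1C(=O)O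
F2 | step 5 | methyl 4-(benzyloxy)-2-methoxy-6-methylbenzoate | COC(=O)c1c(C)cc(OCc2ccccc2)cc1OC
F3 | step 5 | 4-(benzyloxy)-2-methoxy-6-methylbenzoic acid | OC(=O)c1c(C)cc(OCc2ccccc2)cc1OC
F4 | step 5 | 4-(benzyloxy)-2-methoxy-6-methylbenzoyl chloride | ClC(=O)c1c(C)cc(OCc2ccccc2)cc1OC
F5 | step 5 | methyl 4-{[4-(benzyloxy)-2-methoxy-6-methylbenzoyl]oxy}-2-methoxy-6-methylbenzoate | COC(=O)c1c(C)cc(OC(=O)c2c(C)cc(OCc3ccccc3)cc2OC)cc1OC
F6 | step 9 | 2,4-bis(benzyloxy)-6-methylbenzoic trifluoroacetic anhydride | O=C(OC(=O)C(F)(F)F)c1c(C)cc(OCc2ccccc2)cc1OCc1ccccc1
F0 | step 8 | none | none
A1 | alternative 1 | methyl 4-hydroxy-2-methoxy-6-methylbenzoate | COC(=O)c1c(C)cc(O)cc1OC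
A2 | alternative 1 | methyl 2-diazo-4-methyl-3-oxopent-4-enoate | COC(=O)C(=[N+]=[N-])C(=O)C(C)=C
A3 | alternative 1 | methoxyethyne | COC#C
A4 | alternative 2 | methyl 4-{[4-(benzyloxy)-2-hydroxy-6-methylbenzoyl]oxy}-2-hydroxy-6-methylbenzoate | COC(=O)c1c(C)cc(OC(=O)c2c(C)cc(OCc3ccccc3)cc2O)cc1O
A5 | alternative 2 | methyl 4-{[4-(benzyloxy)-2-methylbenzoyl]oxy}-2-methylbenzoate | COC(=O)c1c(C)cc(OC(=O)c2c(C)cc(OCc3ccccc3)cc2)cc1
A6 | alternative 3 | methyl 4-[(4-hydroxy-2-methoxy-6-methylbenzoyl)oxy]-2-methoxy-6-methylbenzoate | COC(=O)c1c(C)cc(OC(=O)c2c(C)cc(O)cc2OC)cc1OC
A7 | alternative 3 | 1,1-dimethoxy-3-(trimethylsilyloxy)buta-1,3-diene | COC(OC)=CC(=C)O[Si](C)(C)C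
A8 | alternative 3 | methyl 4-(but-2-ynoyloxy)-2-methoxy-6-methylbenzoate | CC#CC(=O)Oc1cc(C)c(C(=O)OC)c(OC)c1
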